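Early in a flask of Q with catalyst L, before J and Z have built up, two of us disagree about the share of J in J plus Z, and the earliest reading lies at 0.500 h.

all flasks: L 64 µM
- Sunday's: Q 24 mM; run made earlier
- Wednesday's: Q 98 mM; run made earlier
- flask: Q 49 mM; time 8.0 h

- Sunday's (time / h: J / %, Z / %, Q / %): 1.33: 24.2, 46.1, 1.3; 2.50: 24.2, 47.4, 0; 4.00: 23.1, 48.8, 0; 5.00: 22.8, 49.4, 0; 6.00: 22.9, 49.7, 0.4
- Wednesday's (time / h: J / %, Z / %, Q / %): 0.500: 26.4, 27.4, 20.0; 1.50: 23.7, 46.3, 1.3; 3.00: 23.2, 49.4, 0; 5.00: 23.3, 48.7, 0.9; 6.00: 23.3, 48.9, 0

(standard deviation of a reading: 0.5 percentage points)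



1. share of J in J plus Z at 30 s
2. share of J in J plus Z at 15 min
3. share of J in J plus Z at 8.0 h

At fixed L, Q falls as a pseudo-first-order loss, with a constant of 3.27 h⁻¹ from Sunday's run and 3.22 h⁻¹ from Wednesday's, so I take the flask's percent curves from those runs despite its different charge. The first of us sees J's share in Wednesday's run fall from 49.1 % at 0.500 h to 33.9 % at 1.50 h and reads a relaxation from some moderate starting share down to a plateau. I read a lag instead: in Sunday's run Q is down to 1.3 % at 1.33 h, yet Z climbs from 46.1 % to 49.7 % by 6.00 h, so I put an unseen stage before Z, which makes J grow with time t at first, Z with t squared, and Z/J in proportion to t.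

Wednesday's reading at 0.500 h, taken with Q already down to 20.0 %, then puts the crossing at 0.482 h, and this crossing time t×, the moment Z draws level with J, gives a share of 1/(1 + t/t×) at early times. That is 98.3 % at 30 s and 65.8 % at 15 min, the second less firm because 15 min is not far below Q's lifetime of 0.311 h as read in Wednesday's run. For 8.0 h we both take the plateau of the last readings, 31.9 %.

The forecast, the first side's number for a share “relaxing towards a plateau or equilibrium”, gives 70 %, 57 % and 32 %.

The flask gives 98.3 %, 64.9 % and 32.2 %.

    Q ⇌ E (K = 7.70, k = 0.0270 min⁻¹)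
    Q + L → L + J (k = 420 L mol⁻¹ min⁻¹)
    L + E → L + Z (k = 1100 L mol⁻¹ min⁻¹)
    J ⇌ D (K = 1.20, k = 0.0370 min⁻¹)

The lag view holds at early times, and the relaxation view keeps the late region, where the flask stands at 23.2 % of J and 48.9 % of Z at 8.0 h. In this flask Z drew level with J at 0.473 h, close to the t× of 0.482 h. Carried unchanged to the flask with 0.26 mM of L, t× again gives 98.3 % at 30 s, and that flask stands at 98.3 %, though at 15 min it holds 77.6 % against the 65.8 % of the same reckoning.

(The numbers in the tables come from a simulation for substances that don't exist.)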